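All constants were set for the occasion; what happens was integrated by code.

The constants put Q, J and D on one clock: each step that moves them takes X as a partner, with a = 0.15 M⁻¹ min⁻¹ for Q, b = 0.18 M⁻¹ min⁻¹ for J, and c = 0.102 M⁻¹ min⁻¹ for the two steps out of D together.

    Z + X ⇌ G + L (K1 = 17, k1 = 0.22 M⁻¹ min⁻¹)
    D + X → D.X (k2 = 0.0097 M⁻¹ min⁻¹)
    D + X → G + Z (k3 = 0.092 M⁻¹ min⁻¹)
    Q + X → G + J (k4 = 0.15 M⁻¹ min⁻¹)
    J + X → G + D (k5 = 0.18 M⁻¹ min⁻¹)

| flask | Q | X | time |
|---|---|---|---|
| alder | 0.050 M | 0.300 equiv | 4.0 h |
| ash | 0.050 M | 0.800 equiv | 4.0 h |
| maple | 0.050 M | 2.50 equiv | 4.0 h |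
| larch | 0.050 M | 8.00 equiv | 4.0 h |

- amount of D at the end, in percent of the Q charged for alder, ash, maple, larch, in this order
- how the row runs (rises all the way / hardly changes / falls all the way / falls, then rises / rises, then falls)

- "hardly changes" means that all values lie within two and a half points (for a concentration: within two and a half percent of the largest)
- run time (alder): 4.0 h

Let the dose θ be a times the integral of [X] over the run, so that the fraction of Q left is e^−θ. The arrival dose, the mean dose a Q needs to reach D, is one plus a/b = 1.83. D climbs while θ is below about this value, then falls. Q charged at [Q]₀ gives X the time τ = 1/(a[Q]₀) = 133 min. Two extreme versions of the flask bracket θ, with n the equivalents of X and t the run time.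

X held at its charge, θ = n·t/τ:
alder 0.540, ash 1.44, maple 4.50, larch 14.4

X burnt throughout on time τ, θ = n·f, with f = 0.835:
alder 0.250, ash 0.668, maple 2.09, larch 6.68

With b/a at 1.20, J should burn X about as Q did, so alder, ash and maple should lie near the burnt line. Larch cannot: that line spends 6.68 equivalents of X, and the scheme takes at most 4 per Q, so its dose lies above the line. Ash stays under the arrival dose even when held, maple starts just past it, and larch is far past it. Every step of the chain from Q through J to D runs on the same [X], so the share of D in the Q charged depends on the dose alone (the Bateman solution):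

D/[Q]₀ = ab·[ e^(−θ)/((b−a)(c−a)) + e^(−bθ/a)/((a−b)(c−b)) + e^(−cθ/a)/((a−c)(b−c)) ]

On the burnt line this gives 2.96 % in alder, 14.1 % in ash and 36.2 % in maple. For larch the held and burnt doses give 0.0401 % and 5.75 %. This reckoning commits to a row that rises, then falls, with maple nearest the top.

The forecast gives 3 %, 14 %, 36 % and 1.3 %, so rises, then falls, on the ground that the linear chain from Q to D “has a Bateman solution”.

The flasks give 2.91 %, 13.8 %, 36.2 % and 1.40 %: rises, then falls.

Minus the logarithm of the Q left returns the dose: 0.248 in alder and 2.12 in maple, on the burnt line, and 8.99 in larch, inside its bracket. Maple's dose stands just past the arrival dose, and the row turns at 2.5 equiv. In larch, Q falls under a fiftieth of its charge by 1.42 h, well before the end at 4.0 h, and D ends at 1.40 %.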